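**Plan**

1. Numbering follows 1H-isochromene (C1, O2, C3, C4, C4a, C5 to C8, C8a; side chain C1' to C9'). Ring A is the 2H-pyran and ring B the cyclohexenone.
2. Enabling feature: ring A (O2-C3=C4-C4a=C8a-C1) is the closed valence isomer of the 1-oxatriene O2=C3-C4=C4a-C8a=C1. In addition, C1-C8a=C4a is an allyl unit whose far end C4a is the β-carbon (vinylogous carboxyl carbon) of the C8 enone of ring B.
3. Retrosynthesis: C4-C4a and C1-O2 are cut together, back to allylic β-keto ester 18 (C1-O-CO-C4H2-C3(=O)-propenyl, OMe on C4a). CO2 is a traceless tether and OMe holds C4a at the ketone level. Then follow C1-C8a (Stille), C4a=O (dealkenylation of an isopropenyl group), C7-O (Rubottom) and C6-C1' (Mukaiyama-Michael).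
4. Forward: ring B is the ring of (R)-carvone. The chain from nonan-2-one is joined first, then come the C7 hydroxyl, the C4a oxygen, C1 and the tether. Ring A closes in the last step, without protecting groups.
5. Stereochemistry: C5 of (R)-carvone sends the chain to the opposite face (C6), and the chain sends the oxidant to the opposite face (C7). The carvone centre is then erased as the C4a carbonyl. The key step makes only transient centres and alkene geometries, all of which converge.

Key step: step 10

Remark: 9 and 16 are each drawn as one tautomer. Centres that arise and vanish within a step are left undefined because both configurations lead on: the peroxy carbon of 7, C4a of 8, and C4 and C4a of 19 and 20.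

Step 1
Reactants: 1 nonan-2-one
Product: 2 2-(trimethylsilyloxy)non-1-ene
Conditions: LiN(iPr)2 (LDA), THF, -78 °C; TMSCl, -78 °C to rt
Reagents that add atoms: chlorotrimethylsilane, C[Si](C)(C)Cl
Why: Kinetic enolisation of the methyl ketone at the CH3 side by the hindered amide base, followed by O-silylation (kinetic silyl enol ether formation), should give the terminal enol ether.

Step 2
Reactants: 2 2-(trimethylsilyloxy)non-1-ene; 3 (R)-(-)-carvone
Product: 4 1-[(1S,5R)-2-methyl-5-(prop-1-en-2-yl)-3-(trimethylsilyloxy)cyclohex-2-en-1-yl]nonan-2-one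
Conditions: Tf2NH (3 mol %), CH2Cl2, -78 to -40 °C; Et3N quench
Reagents that add atoms: none
Why: Mukaiyama-Michael addition with silyl transfer, catalysed by the TMSNTf2 that Tf2NH forms from 2: the nucleophile should add axially to the β-carbon of the enone on the face opposite the isopropenyl group, which sets C6 as S, and the silyl group ends on the C8 oxygen, so that the enol ether is fixed toward C7.

Step 3
Reactants: 4 silyl enol ether from step 2
Product: 6 (2S,3S,5R)-2-hydroxy-2-methyl-3-(2-oxononyl)-5-(prop-1-en-2-yl)cyclohexan-1-one, via silyloxy ketone 5 (not isolated)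
Conditions: mCPBA (1.0 equiv), CH2Cl2, -20 °C; then aq. HCl (cat.), THF, 0 °C
Reagents that add atoms: mCPBA, O=C(OO)c1cccc(Cl)c1
Why: Rubottom oxidation: the tetrasubstituted silyl enol ether is much more electron-rich than the isopropenyl group, the C6 chain stands pseudoaxial to avoid allylic strain against the C7 methyl and shields its face, so oxygen should enter anti to the chain (C7 as S, OH trans to the chain), and silyl migration then mild hydrolysis free the tertiary alcohol.

Step 4
Reactants: 6 hydroxy ketone from step 3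
Product: 9 (4S,5R)-4-hydroxy-4-methyl-5-(2-oxononyl)cyclohexane-1,3-dione (same spatial arrangement as in 6; the second descriptor changes by priority only), via methoxy hydroperoxide 7 (not isolated), via TEMPO ether 8 (not isolated)
Conditions: O3, MeOH, -78 °C; TEMPO, FeSO4·7H2O, -78 °C to rt; then mCPBA, CH2Cl2, 0 °C
Reagents that add atoms: TEMPO, CC1(C)CCCC(C)(C)N1[O] (its oxygen becomes the C4a carbonyl oxygen); ozone, [O-][O+]=O, and methanol, CO (their atoms stay only in intermediate 7)
Why: Oxidative dealkenylation: ozonolysis in methanol gives hydroperoxide 7, divalent iron cleaves its O-O bond, β-scission of the alkoxy radical expels methyl acetate, TEMPO traps the secondary C4a radical and peracid oxidation of alkoxyamine 8 gives the ketone, so the now useless carvone stereocentre becomes the C4a carbonyl while the saturated ketones and the tertiary alcohol are inert.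

Step 5
Reactants: 9 dione from step 4
Product: 10 (5S,6S)-6-hydroxy-3-methoxy-6-methyl-5-(2-oxononyl)cyclohex-2-en-1-one
Conditions: MeOH, TsOH·H2O (5 mol %), 3 Å MS, rt
Reagents that add atoms: methanol, CO
Why: Acid-catalysed enol etherification of a 1,3-dione under equilibrium control: methanol should attack the C4a carbonyl, which is flanked by CH2, and not the C8 carbonyl, which is flanked by the fully substituted C7 and hydrogen-bonded to its OH.

Step 6
Reactants: 10 vinylogous ester from step 5
Product: 11 (5S,6S)-6-hydroxy-2-iodo-3-methoxy-6-methyl-5-(2-oxononyl)cyclohex-2-en-1-one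
Conditions: NIS, MeCN, 0 °C to rt, dark
Reagents that add atoms: N-iodosuccinimide, O=C1CCC(=O)N1I
Why: Electrophilic α-iodination of a vinylogous ester: C8a is the enol-ether β-carbon and the most nucleophilic carbon of 10, so it should be iodinated in preference to the α-positions of the saturated ketone.

Step 7
Reactants: 11 iodide from step 6; 12 (tributylstannyl)methanol
Product: 13 (5S,6S)-6-hydroxy-2-(hydroxymethyl)-3-methoxy-6-methyl-5-(2-oxononyl)cyclohex-2-en-1-one
Conditions: Pd(PPh3)4 (5 mol %), dioxane, 90 °C
Reagents that add atoms: none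
Why: Stille cross-coupling (hydroxymethylation) of an α-iodoenone: oxidative addition into the C8a-I bond and selective transfer of the oxygen-bearing CH2OH group from tin should install C1 under neutral conditions that leave the ketones, the vinylogous ester and the tertiary alcohol alone.

Step 8
Reactants: 14 Meldrum's acid; 15 (E)-crotonyl chloride
Product: 16 5-[(E)-1-hydroxybut-2-enylidene]-2,2-dimethyl-1,3-dioxane-4,6-dione
Conditions: pyridine (2 equiv), CH2Cl2, 0 °C to rt
Reagents that add atoms: none
Why: C-acylation of Meldrum's acid by an acid chloride gives the enolic acyl Meldrum's acid, a storable acylketene precursor, with the E alkene untouched.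

Step 9
Reactants: 13 allylic alcohol from step 7; 16 acyl Meldrum's acid (1.05 equiv)
Product: 18 [(4S,5S)-5-hydroxy-2-methoxy-5-methyl-6-oxo-4-(2-oxononyl)cyclohex-1-en-1-yl]methyl (E)-3-oxohex-4-enoate, via crotonoylketene 17 (not isolated)
Conditions: toluene, 85 °C
Reagents that add atoms: none
Why: Thermal cycloreversion of the acyl Meldrum's acid releases acylketene 17, which the unhindered primary C1 alcohol should trap much faster than the hindered, hydrogen-bonded tertiary C7 alcohol (β-keto ester synthesis through an acylketene), at a temperature below that of the rearrangement.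

Step 10
Reactants: 18 allylic β-keto ester from step 9
Product: 22 (6S,7S)-7-hydroxy-7-methyl-6-(2-oxononyl)-3-[(E)-prop-1-enyl]-6,7-dihydro-1H-isochromen-8(5H)-one (target), via Carroll acid 19 (not isolated), via methoxy ketone 20 (not isolated), via oxatriene 21 (not isolated)
Conditions: DMAP (0.1 equiv), 4 Å MS, BHT (trace), mesitylene (0.01 M), 150 °C, Ar
Reagents that add atoms: none
Why: Proposed new method: the ester-enol tautomer of 18 is an allyl vinyl ether (C4=C(OH)-O-C1-C8a=C4a), so heating should start a Carroll [3,3] shift through a six-membered transition state that bonds C4 to C4a, breaks the old C1-O(ester) bond and gives β-keto acid 19 with an exocyclic C8a=C1 methylene; 19 loses CO2 (which carries off the oxygen that stood on C1), the resulting β-methoxy ketone 20 expels MeOH (E1cB, DMAP as base, sieves as sink), and 1-oxatriene 21 results. The closest known reaction types are the Carroll (Kimel-Cope) rearrangement of simple allylic acetoacetates, Claisen shifts of cyclohexenylmethanol derivatives (quaternary carbon plus exocyclic methylene) and of glycal esters (C-C bond formed at an oxygen-bearing alkene carbon), and the Knoevenagel/oxa-6π route to 2H-pyrans; what is new is the allyl partner, a 3-alkoxy-2-(acyloxymethyl)enone, and the coupling of the four events. Ring A, the only ring closed, forms by thermal disrotatory oxa-6π electrocyclisation of (Z)-21, in which the C3 ketone oxygen becomes O2 and bonds to C1; closure should be downhill because a cross-conjugated bis-exocyclic dienone turns into the linearly conjugated, doubly vinylogous ester O2-C3=C4-C4a=C8a-C8=O. No lasting stereocentre is made: C4 and C4a of 19 and 20 are erased by the elimination and C1 is a CH2 group, so both faces of C4a and both alkene geometries converge, (E)-21 being fed into (Z)-21 by reversible addition of MeOH or DMAP at C4a, while C6 and C7 carry no acidic hydrogen and stay as set. The step needs C4 to bond to C4a and not to C1, and this is secured by the tether, since only C4a can be reached through the six-membered array, helped by an apolar solvent that disfavours ionisation of the allylic ester. The OMe donor on the allyl terminus C4a and the C8 acyl group on C8a both sit at positions known to speed up aliphatic Claisen shifts, and because carboxylate is a better leaving group than methoxide even a stepwise Michael-type attack of C4 on C4a would collapse to the same acid 19.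

**Compound list**

1 | nonan-2-one | CCCCCCCC(C)=O | starting material
2 | 2-(trimethylsilyloxy)non-1-ene | C=C(O[Si](C)(C)C)CCCCCCC | intermediate
3 | (R)-(-)-carvone | C=C(C)[C@H]1CC(=O)C(C)=CC1 | starting material
4 | 1-[(1S,5R)-2-methyl-5-(prop-1-en-2-yl)-3-(trimethylsilyloxy)cyclohex-2-en-1-yl]nonan-2-one | C=C(C)[C@H]1CC(O[Si](C)(C)C)=C(C)[C@H](CC(=O)CCCCCCC)C1 | intermediate
5 | (2S,3S,5R)-2-methyl-3-(2-oxononyl)-5-(prop-1-en-2-yl)-2-(trimethylsilyloxy)cyclohexan-1-one | C=C(C)[C@H]1CC(=O)[C@@](C)(O[Si](C)(C)C)[C@H](CC(=O)CCCCCCC)C1 | intermediate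
6 | (2S,3S,5R)-2-hydroxy-2-methyl-3-(2-oxononyl)-5-(prop-1-en-2-yl)cyclohexan-1-one | C=C(C)[C@H]1CC(=O)[C@@](C)(O)[C@H](CC(=O)CCCCCCC)C1 | intermediate
7 | (2S,3S,5R)-5-(1-hydroperoxy-1-methoxyethyl)-2-hydroxy-2-methyl-3-(2-oxononyl)cyclohexan-1-one | COC(C)(OO)[C@H]1CC(=O)[C@@](C)(O)[C@H](CC(=O)CCCCCCC)C1 | intermediate
8 | (2S,3S)-2-hydroxy-2-methyl-3-(2-oxononyl)-5-[(2,2,6,6-tetramethylpiperidin-1-yl)oxy]cyclohexan-1-one, both C5 epimers | CC1(C)CCCC(C)(C)N1OC1CC(=O)[C@@](C)(O)[C@H](CC(=O)CCCCCCC)C1 | intermediate
9 | (4S,5R)-4-hydroxy-4-methyl-5-(2-oxononyl)cyclohexane-1,3-dione | O=C1CC(=O)[C@@](C)(O)[C@H](CC(=O)CCCCCCC)C1 | intermediate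
10 | (5S,6S)-6-hydroxy-3-methoxy-6-methyl-5-(2-oxononyl)cyclohex-2-en-1-one | COC1=CC(=O)[C@@](C)(O)[C@H](CC(=O)CCCCCCC)C1 | intermediate
11 | (5S,6S)-6-hydroxy-2-iodo-3-methoxy-6-methyl-5-(2-oxononyl)cyclohex-2-en-1-one | COC1=C(I)C(=O)[C@@](C)(O)[C@H](CC(=O)CCCCCCC)C1 | intermediate
12 | (tributylstannyl)methanol | CCCC[Sn](CCCC)(CCCC)CO | starting material
13 | (5S,6S)-6-hydroxy-2-(hydroxymethyl)-3-methoxy-6-methyl-5-(2-oxononyl)cyclohex-2-en-1-one | COC1=C(CO)C(=O)[C@@](C)(O)[C@H](CC(=O)CCCCCCC)C1 | intermediate
14 | Meldrum's acid (2,2-dimethyl-1,3-dioxane-4,6-dione) | CC1(C)OC(=O)CC(=O)O1 | starting material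
15 | (E)-crotonyl chloride | C/C=C/C(=O)Cl | starting material
16 | 5-[(E)-1-hydroxybut-2-enylidene]-2,2-dimethyl-1,3-dioxane-4,6-dione | C/C=C/C(O)=C1C(=O)OC(C)(C)OC1=O | intermediate
17 | (E)-hexa-1,4-diene-1,3-dione (crotonoylketene) | C/C=C/C(=O)C=C=O | intermediate
18 | [(4S,5S)-5-hydroxy-2-methoxy-5-methyl-6-oxo-4-(2-oxononyl)cyclohex-1-en-1-yl]methyl (E)-3-oxohex-4-enoate | COC1=C(COC(=O)CC(=O)/C=C/C)C(=O)[C@@](C)(O)[C@H](CC(=O)CCCCCCC)C1 | intermediate
19 | (E)-2-[(4S,5S)-4-hydroxy-1-methoxy-4-methyl-2-methylidene-3-oxo-5-(2-oxononyl)cyclohexyl]-3-oxohex-4-enoic acid, ring C1 and acid C2 undefined | C=C1C(=O)[C@@](C)(O)[C@H](CC(=O)CCCCCCC)CC1(OC)C(C(=O)O)C(=O)/C=C/C | intermediate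
20 | (5S,6S)-6-hydroxy-3-methoxy-6-methyl-2-methylidene-5-(2-oxononyl)-3-[(E)-2-oxopent-3-enyl]cyclohexan-1-one, C3 undefined | C=C1C(=O)[C@@](C)(O)[C@H](CC(=O)CCCCCCC)CC1(OC)CC(=O)/C=C/C | intermediate
21 | (3Z,5S,6S)-6-hydroxy-6-methyl-2-methylidene-5-(2-oxononyl)-3-[(E)-2-oxopent-3-enylidene]cyclohexan-1-one (the isomer that closes) | C=C1C(=O)[C@@](C)(O)[C@H](CC(=O)CCCCCCC)C/C1=C/C(=O)/C=C/C | intermediate
22 | (6S,7S)-7-hydroxy-7-methyl-6-(2-oxononyl)-3-[(E)-prop-1-enyl]-6,7-dihydro-1H-isochromen-8(5H)-one | C/C=C/C1=CC2=C(CO1)C(=O)[C@@](C)(O)[C@H](CC(=O)CCCCCCC)C2 | target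

**Step count and risks**

Total step count: 10. Longest linear sequence: 9 (steps 1 to 7, 9 and 10).

Steps most likely to fail:

1. Step 10.
   - What may go wrong: the [3,3] shift may need a temperature at which the tether is lost by retro-ene cleavage to the acylketene. The allylic ester may also ionise and recombine at C1, or the trienyl pyran may decompose.
   - Fallback (known chemistry): it sets out from 13 and returns at 22. C4-C4a is made by cross-coupling and ring A is closed at O2-C3 instead.
   - The primary alcohol of 13 is silylated (TBSCl, imidazole, DMF) to the silyl ether F1.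
   - The vinylogous ester is saponified (LiOH, THF/H2O) to the 2-substituted 1,3-dione F2.
   - O-triflation at the less hindered C4a oxygen (Tf2O, 2,6-lutidine, CH2Cl2, -78 °C) gives the vinylogous triflate F3.
   - Sonogashira coupling with commercial (E)-pent-3-en-1-yne (PdCl2(PPh3)2, CuI, Et3N) gives the dienynone F4.
   - HF·pyridine frees the enynol F5.
   - A 6-endo-dig cycloisomerisation (AuCl(PPh3)/AgOTf, CH2Cl2) then gives 22. In it the C1 hydroxyl adds to C3, the electrophilic δ-carbon of the ynenone.

2. Step 4.
   - What may go wrong: the enolic 1,3-dione may be over-oxidised by the peracid, or the hydroxylamine may be lost from the β-aminoxy ketone by β-elimination before oxidation.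
   - Fallback: it sets out from 6 and returns at 9.
   - Ozonolysis in MeOH followed by Cu(OAc)2·H2O and FeSO4·7H2O (dealkenylative fragmentation to an alkene) gives the conjugated enone F6.
   - Nucleophilic epoxidation (t-BuOOH, DBU, CH2Cl2) gives the epoxy ketone F7.
   - Isomerisation of the α,β-epoxy ketone to the β-diketone (Pd(PPh3)4, dppe, toluene, 100 °C) gives 9.

3. Step 2.
   - What may go wrong: addition of a ketone-derived silyl enol ether to the α-methyl enone may be sluggish. The product enol ether may also be protodesilylated, which loses the regiochemical information needed in step 3.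
   - Fallback: it sets out from 3 and returns at 6, and it builds the chain in two pieces.
   - S-ethyl thioacetate is converted (LiN(iPr)2, TMSCl, THF, -78 °C) into the more nucleophilic ketene silyl thioacetal F8.
   - Mukaiyama-Michael addition of F8 to 3 under the conditions of step 2 gives the silyl enol ether thioester F9.
   - Rubottom oxidation as in step 3 gives the hydroxy ketone thioester F10.
   - Fukuyama coupling with commercial n-heptylzinc bromide, C7H15ZnBr (PdCl2(PPh3)2, toluene/THF, rt), turns the thioester into the heptyl ketone 6 without touching the ring ketone.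

**Further compounds**

F1 | step 10 | (5S,6S)-2-[(tert-butyldimethylsilyloxy)methyl]-6-hydroxy-3-methoxy-6-methyl-5-(2-oxononyl)cyclohex-2-en-1-one | COC1=C(CO[Si](C)(C)C(C)(C)C)C(=O)[C@@](C)(O)[C@H](CC(=O)CCCCCCC)C1
F2 | step 10 | (5S,6S)-2-[(tert-butyldimethylsilyloxy)methyl]-3,6-dihydroxy-6-methyl-5-(2-oxononyl)cyclohex-2-en-1-one (enol form of the 1,3-dione) | OC1=C(CO[Si](C)(C)C(C)(C)C)C(=O)[C@@](C)(O)[C@H](CC(=O)CCCCCCC)C1
F3 | step 10 | (4S,5S)-2-[(tert-butyldimethylsilyloxy)methyl]-4-hydroxy-4-methyl-3-oxo-5-(2-oxononyl)cyclohex-1-en-1-yl trifluoromethanesulfonate | O=S(=O)(OC1=C(CO[Si](C)(C)C(C)(C)C)C(=O)[C@@](C)(O)[C@H](CC(=O)CCCCCCC)C1)C(F)(F)F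
F4 | step 10 | (5S,6S)-2-[(tert-butyldimethylsilyloxy)methyl]-6-hydroxy-6-methyl-5-(2-oxononyl)-3-[(E)-pent-3-en-1-ynyl]cyclohex-2-en-1-one | C/C=C/C#CC1=C(CO[Si](C)(C)C(C)(C)C)C(=O)[C@@](C)(O)[C@H](CC(=O)CCCCCCC)C1
F5 | step 10 | (5S,6S)-6-hydroxy-2-(hydroxymethyl)-6-methyl-5-(2-oxononyl)-3-[(E)-pent-3-en-1-ynyl]cyclohex-2-en-1-one | C/C=C/C#CC1=C(CO)C(=O)[C@@](C)(O)[C@H](CC(=O)CCCCCCC)C1
F6 | step 4 | (5S,6S)-6-hydroxy-6-methyl-5-(2-oxononyl)cyclohex-2-en-1-one | C1=CC(=O)[C@@](C)(O)[C@H](CC(=O)CCCCCCC)C1
F7 | step 4 | 2,3-epoxide of F6 (epoxide face undefined) | C12OC1C(=O)[C@@](C)(O)[C@H](CC(=O)CCCCCCC)C2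
F8 | step 2 | 1-(ethylsulfanyl)-1-(trimethylsilyloxy)ethene | C=C(O[Si](C)(C)C)SCC
F9 | step 2 | S-ethyl 2-[(1S,5R)-2-methyl-5-(prop-1-en-2-yl)-3-(trimethylsilyloxy)cyclohex-2-en-1-yl]ethanethioate | C=C(C)[C@H]1CC(O[Si](C)(C)C)=C(C)[C@H](CC(=O)SCC)C1
F10 | step 2 | S-ethyl 2-[(1S,2S,5R)-2-hydroxy-2-methyl-3-oxo-5-(prop-1-en-2-yl)cyclohexyl]ethanethioate | C=C(C)[C@H]1CC(=O)[C@@](C)(O)[C@H](CC(=O)SCC)C1
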